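Numbering used throughout: dihydrobenzofuran positions O1, C2, C3, C3a, C4–C7, C7a; C9 is the CH2 group on C3; ring A is the benzo ring, ring B the oxygen ring. Positions of the four-membered lactone are written "lactone C3" and "lactone C4". Compound numbers are those of the steps and the compound list.

## Analysis of the target

Target 21 is a 2,3-dihydrobenzofuran neolignan. Ring A (C3a, C4, C5, C6, C7, C7a) carries an allyl group at C5 and a methoxy group at C7. Ring B (O1, C2, C3, C3a, C7a) carries a 4-hydroxy-3-methoxyphenyl group at C2 and, at C3, the CH2 group C9, whose oxygen is the phenolic oxygen of a 4-allyl-2-methoxyphenyl unit. The only stereocentres are C2 (S) and C3 (R); they are adjacent and trans, with the C2 aryl group and C9 on opposite faces of ring B. Trans is the more stable arrangement, but C3 can be equilibrated only while C9 is still a carbonyl group. The sensitive groups are two allylbenzene units (no hydrogenation, hydroboration, ozonolysis or electrophilic halogen, and no hot strong base, which moves the double bond into conjugation), a free phenol para to the benzylic C2–O1 bond (quinone methide formation can open ring B) and three electron-rich arenes. The difficulty lies in the absolute configuration at C2, a benzylic ether carbon with no functional group of its own in the target, and in joining two very similar guaiacyl halves without confusing their oxygens. The route rests on one observation: C2, C3 and C9 stand at the oxidation levels of an aldehyde carbon, an enolate carbon and a carboxyl carbon, so with one oxygen they fold into a 2-oxetanone, and O1, the phenolic oxygen ortho to C3a, sits where it can later displace the lactone oxygen at C2.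

## Retrosynthetic reasoning

21 from 20. The free phenol is carried as its methanesulfonate and released last. Until then this oxygen must be neither acidic nor nucleophilic, so that it does not compete in the ether formation at C9, and an electron-withdrawing sulfonate serves the key step as well.

20 from 18 and 19. The C9–O bond is cut. A primary alcohol and a phenol of pKa about 10 are the ideal pair for a Mitsunobu coupling, the cut is convergent, and 19 arrives with its allyl group untouched by all earlier chemistry. Cutting the O–aryl bond instead would require arylation with an electron-rich, unactivated arene.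

18 from 17. C9 is taken back to the ester oxidation level. This costs one hydride reduction and gives C3 an acidic hydrogen.

17 from 16. The trans ester is the equilibrium partner of the cis ester, so C3 need not be set correctly when it is first formed. Only C2 has to be delivered with defined absolute configuration, and the base used must leave it alone.

16 from 13. The O1–C2 bond (and the ester O–methyl bond) is cut and the carboxyl group is folded back onto C2 as a four-membered lactone. In the forward direction, removing the silyl group from the ring A oxygen frees a phenoxide that is to attack lactone C4 from the side opposite the ring oxygen. This forms ring B with inversion and liberates the carboxylate, which is methylated. The cut is made at O1–C2 because this is the one ring B bond that can be formed by substitution at a centre whose configuration was fixed earlier. The lactone carbon must therefore have the mirror configuration of C2.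

13 from 9 and 11. The lactone is cut across the C2–C3 bond and the acyl C–O bond, a retro [2+2] into an arylketene (from acid chloride 9) and aldehyde 11. This single catalytic step joins the two aromatic halves, makes both stereocentres and puts C9 at the right oxidation level. A silylated cinchona alkaloid with a lithium Lewis acid is the catalyst system.

11 from 10. O-Sulfonylation of vanillin.

9 from 8, 7, 6 and 5. The acid chloride comes from acid 8, reached by one-carbon homologation of the silylated salicylaldehyde 5: methoxymethylenation to 6, hydrolysis to 7 and oxidation to 8. These mild conditions spare the allyl group and the aryl silyl ether.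

5 from 4, 3, 1 and 2. The silyl ether comes from phenol 4. Its allyl group is placed by O-allylation of 1 with 2 and a para Claisen rearrangement of 3. Both ortho positions of 3 are occupied, so the allyl group can end only at C5.

## Alternatives that were turned down

Alternative 1: ring B is cut at C2–C3 and closed by intramolecular carbenoid C–H insertion. The aryldiazoacetate A2 is decomposed by Rh2(R-PTTL)4 (dirhodium tetrakis[N-phthaloyl-(R)-tert-leucinate]), and the carbenoid inserts into the benzylic C–H bond of its own benzyl ether to give the cis bromo ester A1. In its favour, this ring closure is the best established asymmetric entry to cis 2-aryl-2,3-dihydrobenzofuran-3-carboxylates, it sets both centres under catalyst control, and A1 would enter the same end game as 16. Against it, a rhodium carbenoid cyclopropanates alkenes, so the ring A allyl group cannot be present; hence the bromine in A1 and a late palladium-catalysed allylation that must not isomerise either allyl group. It also needs a diazo transfer onto an electron-rich arylacetate and a costly catalyst. On the reliability of the ring-forming step it is stronger than the chosen route. The chosen route offers instead both allyl groups in place from the start, no diazo compound and no noble metal, at the price of an untested ring switch.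

Alternative 2: ring A itself is disconnected (C3a–C7a, C6–C7 and C7–O) to a furan and an alkyne. (Ph3P)AuNTf2 activates the ethynyl ether A4, the furan carbon attacks the oxygen-bearing alkyne carbon, and the furan reopens and recloses as a phenol, giving A3 with rings A and B formed together. In its favour, the skeleton is assembled late and the stereocentres are not touched in the key step. Against it, the key step creates no stereocentre, so C2 and C3 must be set beforehand in the acyclic A4. A4 combines a 2,4-disubstituted furan with an ethynyl ether of a secondary benzylic alcohol; the furan is laborious to make and the ether is thermally labile. Cationic gold can also engage the allyl groups, and the new phenol in A3 still needs methylation. It is longer and no stronger on any point that matters here. The chosen route makes both stereocentres in the step that joins the halves and takes ring A intact from a commodity aldehyde.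

Alternative 3: C3–C3a and C9–O are cut. Bu3SnH and AIBN generate the ring A aryl radical from the bromo ether A6, it closes 5-exo onto the vinyl group, and TEMPO traps the primary radical to give the trans alkoxyamine A5. In its favour, this is the shortest plan: the 5-exo closure is very fast, it is trans-selective by itself and it leaves C9 oxygenated. Against it, Bu3SnH and TEMPO consume each other, and Bu3SnH reduces the primary radical in competition with trapping. C3 is set by substrate control only, and a cis isomer cannot be corrected because C3 has no acidifying group. A6 is a benzylic and allylic aryl ether prone to ionisation and loss of configuration, and tin is used in stoichiometric amount. On step economy it is stronger. The chosen route offers catalyst-set configuration at C2, thermodynamic correction of C3 and no tin.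

Key step: step 9

Assumption: O-trimethylsilylquinine is taken to induce the (3R,4R) lactone, by analogy with the sense in which quinine-derived catalysts deliver substituted ketenes to electrophiles; if the sense proves opposite, O-trimethylsilylquinidine is used and nothing else changes.

## Route

Step 1
Reactants: 1 o-vanillin; 2 allyl bromide
Product: 3 2-(allyloxy)-3-methoxybenzaldehyde
Conditions: K2CO3, DMF, rt
Reagents that add atoms: none
Why: Williamson O-alkylation of the phenoxide of 1 with the allylic bromide 2 (SN2); the chelated phenol is acidic enough for K2CO3.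

Step 2
Reactants: 3 2-(allyloxy)-3-methoxybenzaldehyde
Product: 4 5-allyl-2-hydroxy-3-methoxybenzaldehyde
Conditions: neat (or N,N-diethylaniline), 200 °C, Ar
Reagents that add atoms: none
Why: Aromatic para Claisen rearrangement: both ortho positions of 3 are substituted, so two successive [3,3] shifts (Claisen, then Cope) carry the allyl group to the free para position and tautomerisation restores the phenol; the allyl group therefore ends para to the future O1 without a regiochemical choice.

Step 3
Reactants: 4 5-allyl-2-hydroxy-3-methoxybenzaldehyde
Product: 5 5-allyl-2-(tert-butyldimethylsilyloxy)-3-methoxybenzaldehyde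
Conditions: TBSCl, imidazole, DMF, rt
Reagents that add atoms: tert-butyldimethylsilyl chloride, CC(C)(C)[Si](C)(C)Cl
Why: Imidazole-assisted silylation of the phenol; the aryl silyl ether should survive the ylide, dilute acid, chlorite and tertiary amines of the following steps and is cleaved by fluoride when the phenoxide is wanted.

Step 4
Reactants: 5 5-allyl-2-(tert-butyldimethylsilyloxy)-3-methoxybenzaldehyde
Product: 6 [4-allyl-2-methoxy-6-(2-methoxyethenyl)phenoxy](tert-butyl)dimethylsilane (E/Z mixture)
Conditions: Ph3P(CH2OMe)Cl, KN(SiMe3)2, THF, 0 °C; then 5, −78 °C to rt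
Reagents that add atoms: (methoxymethyl)triphenylphosphonium chloride, COC[P+](c1ccccc1)(c1ccccc1)c1ccccc1.[Cl-]
Why: Wittig reaction with the methoxymethylene ylide adds the carbon that becomes C9; the E/Z ratio is of no consequence because both isomers hydrolyse to the same aldehyde.

Step 5
Reactants: 6 [4-allyl-2-methoxy-6-(2-methoxyethenyl)phenoxy](tert-butyl)dimethylsilane
Product: 7 2-[5-allyl-2-(tert-butyldimethylsilyloxy)-3-methoxyphenyl]acetaldehyde
Conditions: 2 M aq. HCl, THF, rt; crude product used at once
Reagents that add atoms: water, O
Why: Acid-catalysed enol ether hydrolysis (C-protonation, hydration of the oxocarbenium ion, loss of methanol); aryl silyl ethers and terminal alkenes tolerate dilute acid at room temperature, and the arylacetaldehyde is not stored because it self-condenses.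

Step 6
Reactants: 7 2-[5-allyl-2-(tert-butyldimethylsilyloxy)-3-methoxyphenyl]acetaldehyde
Product: 8 2-[5-allyl-2-(tert-butyldimethylsilyloxy)-3-methoxyphenyl]acetic acid
Conditions: NaClO2, NaH2PO4, 2-methyl-2-butene, t-BuOH/H2O, 0 °C to rt
Reagents that add atoms: sodium chlorite, [Na+].[O-]Cl=O
Why: Pinnick oxidation: chlorous acid oxidises the aldehyde selectively, and excess 2-methyl-2-butene removes HOCl before it can chlorinate the electron-rich ring or the allyl group.

Step 7
Reactants: 8 2-[5-allyl-2-(tert-butyldimethylsilyloxy)-3-methoxyphenyl]acetic acid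
Product: 9 2-[5-allyl-2-(tert-butyldimethylsilyloxy)-3-methoxyphenyl]acetyl chloride
Conditions: (COCl)2, DMF (cat.), CH2Cl2, 0 °C to rt; evaporate, use crude
Reagents that add atoms: oxalyl chloride, O=C(Cl)C(=O)Cl
Why: Acid chloride formation through the chloroiminium species from DMF; all by-products are volatile, so crude 9 serves directly as the ketene source.

Step 8
Reactants: 10 vanillin
Product: 11 4-formyl-2-methoxyphenyl methanesulfonate
Conditions: MsCl, Et3N, CH2Cl2, 0 °C
Reagents that add atoms: methanesulfonyl chloride, CS(=O)(=O)Cl
Why: O-Sulfonylation of the phenol; the mesylate is inert to tertiary amines, fluoride, hydride and Mitsunobu conditions, and as an acceptor it makes the aldehyde more electrophilic and deactivates the future C2 towards ionisation.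

Step 9
Reactants: 9 2-[5-allyl-2-(tert-butyldimethylsilyloxy)-3-methoxyphenyl]acetyl chloride; 11 4-formyl-2-methoxyphenyl methanesulfonate
Product: 13 (3R,4R)-3-[5-allyl-2-(tert-butyldimethylsilyloxy)-3-methoxyphenyl]-4-[3-methoxy-4-(methanesulfonyloxy)phenyl]oxetan-2-one (cis lactone), via arylketene 12 (not isolated)
Conditions: O-trimethylsilylquinine (15 mol %), LiClO4 (2 equiv), i-Pr2NEt (2.5 equiv), CH2Cl2/Et2O, −78 °C, 9 added slowly by syringe pump
Reagents that add atoms: none
Why: i-Pr2NEt dehydrochlorinates 9 to arylketene 12, and the quinuclidine nitrogen of the alkaloid adds to it in the ketene plane on the side of hydrogen, giving a Z-configured acylammonium enolate. LiClO4 binds the enolate oxygen and the carbonyl oxygen of 11 in a closed six-membered chair transition state, in which the enolate carbon adds to the aldehyde carbon and forms the bond that becomes C2–C3. The lithium alkoxide then attacks the acylammonium carbon (4-exo-trig acyl substitution), which closes the oxetanone, forms the acyl C–O bond and returns the catalyst. The closest known reaction type is the cinchona alkaloid and lithium salt-catalysed cyclocondensation of acid chlorides with aldehydes to cis 3,4-disubstituted beta-lactones; a monoaryl ketene is a less usual partner in it but forms readily from an arylacetyl chloride. Lactone C3 is set by the alkaloid, whose quinoline and silyloxy groups cover one face of the enolate; lactone C4, the future C2, follows from it through the chair with the aldehyde aryl group pseudo-equatorial, hence cis and, with the quinine-derived catalyst, (3R,4R). The step needs cross-addition to win over ketene dimerisation and over the uncatalysed background: slow addition keeps 12 dilute, and the para mesyloxy group makes 11 a better electrophile than a vanillin ether. The same group withdraws electron density from lactone C4, so the 4-aryl lactone should neither ionise nor decarboxylate under the conditions.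

Step 10
Reactants: 13 (3R,4R)-3-[5-allyl-2-(tert-butyldimethylsilyloxy)-3-methoxyphenyl]-4-[3-methoxy-4-(methanesulfonyloxy)phenyl]oxetan-2-one
Product: 16 methyl (2S,3R)-5-allyl-7-methoxy-2-[3-methoxy-4-(methanesulfonyloxy)phenyl]-2,3-dihydrobenzofuran-3-carboxylate (cis ester), via caesium phenoxide 14 (not isolated), via caesium carboxylate 15 (not isolated)
Conditions: CsF (2 equiv), DMF, 0 °C to rt; then MeI (5 equiv), rt
Reagents that add atoms: iodomethane, CI
Why: Proposed new method: CsF cleaves the aryl silyl ether, and the ring A phenoxide of 14, tethered through two ring carbons to lactone C3, should attack lactone C4 anti to the ring oxygen (intramolecular SN2 with alkyl–oxygen cleavage, 5-exo-tet, carboxylate as leaving group, about 23 kcal/mol of strain released); this forms O1–C2 with inversion, (4R) becoming (2S), leaves C3 untouched and so gives the cis salt 15, which is methylated in the same flask; the closest known reaction types are the SN2 opening of beta-lactones at C4 with inversion by phenoxides and other soft nucleophiles and the ring expansion of beta-lactones by tethered oxygen nucleophiles.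

Step 11
Reactants: 16 methyl (2S,3R)-5-allyl-7-methoxy-2-[3-methoxy-4-(methanesulfonyloxy)phenyl]-2,3-dihydrobenzofuran-3-carboxylate
Product: 17 methyl (2S,3S)-5-allyl-7-methoxy-2-[3-methoxy-4-(methanesulfonyloxy)phenyl]-2,3-dihydrobenzofuran-3-carboxylate (trans ester)
Conditions: DBU (0.5 equiv), toluene, 50 °C
Reagents that add atoms: none
Why: Base-mediated epimerisation at C3 through the ester enolate, a known correction for 2-aryl-2,3-dihydrobenzofuran-3-carboxylates, should strongly favour the trans isomer with aryl and ester on opposite faces. C2 keeps its configuration because beta-elimination of O1 is slow (the ring C2–O1 bond is nearly orthogonal to the enolate pi system), and DBU does not attack the mesylate.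

Step 12
Reactants: 17 methyl (2S,3S)-5-allyl-7-methoxy-2-[3-methoxy-4-(methanesulfonyloxy)phenyl]-2,3-dihydrobenzofuran-3-carboxylate
Product: 18 4-[(2S,3R)-5-allyl-3-(hydroxymethyl)-7-methoxy-2,3-dihydrobenzofuran-2-yl]-2-methoxyphenyl methanesulfonate (trans)
Conditions: i-Bu2AlH (2.5 equiv), CH2Cl2, −78 to 0 °C; aq. KNaC4H4O6 work-up
Reagents that add atoms: none
Why: Hydride reduction of the ester to the primary alcohol; i-Bu2AlH at low temperature leaves the aryl mesylate and the alkenes alone. The descriptor at C3 changes from S to R only because C9 drops in priority; after this step C3 can no longer epimerise.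

Step 13
Reactants: 18 4-[(2S,3R)-5-allyl-3-(hydroxymethyl)-7-methoxy-2,3-dihydrobenzofuran-2-yl]-2-methoxyphenyl methanesulfonate; 19 eugenol
Product: 20 4-[(2S,3R)-5-allyl-3-[(4-allyl-2-methoxyphenoxy)methyl]-7-methoxy-2,3-dihydrobenzofuran-2-yl]-2-methoxyphenyl methanesulfonate
Conditions: PPh3, DIAD, THF, 0 °C to rt
Reagents that add atoms: none
Why: Mitsunobu etherification: the primary alkoxyphosphonium ion at C9, which is not a stereocentre, is displaced by the phenoxide of 19 (pKa about 10); the mesylate keeps the second phenolic oxygen out of the reaction.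

Step 14
Reactants: 20 4-[(2S,3R)-5-allyl-3-[(4-allyl-2-methoxyphenoxy)methyl]-7-methoxy-2,3-dihydrobenzofuran-2-yl]-2-methoxyphenyl methanesulfonate
Product: 21 4-[(2S,3R)-5-allyl-3-[(4-allyl-2-methoxyphenoxy)methyl]-7-methoxy-2,3-dihydrobenzofuran-2-yl]-2-methoxyphenol (target)
Conditions: LiN(i-Pr)2 (3 equiv), THF, −78 to 0 °C; aq. NH4Cl
Reagents that add atoms: none
Why: Known mild cleavage of aryl mesylates by amide base: deprotonation of the mesyl methyl group and E1cB loss of the aryloxide, the sulfene being taken up by the amide. This avoids hot hydroxide; at low temperature the allyl groups, the ethers and both stereocentres should be untouched.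

## Compound list

1 | o-vanillin (2-hydroxy-3-methoxybenzaldehyde) | COc1cccc(C=O)c1O | starting material
2 | allyl bromide (3-bromoprop-1-ene) | C=CCBr | starting material
3 | 2-(allyloxy)-3-methoxybenzaldehyde | C=CCOc1c(OC)cccc1C=O | intermediate
4 | 5-allyl-2-hydroxy-3-methoxybenzaldehyde | C=CCc1cc(C=O)c(O)c(OC)c1 | intermediate
5 | 5-allyl-2-(tert-butyldimethylsilyloxy)-3-methoxybenzaldehyde | C=CCc1cc(C=O)c(O[Si](C)(C)C(C)(C)C)c(OC)c1 | intermediate
6 | [4-allyl-2-methoxy-6-(2-methoxyethenyl)phenoxy](tert-butyl)dimethylsilane, E/Z mixture | COC=Cc1cc(CC=C)cc(OC)c1O[Si](C)(C)C(C)(C)C | intermediate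
7 | 2-[5-allyl-2-(tert-butyldimethylsilyloxy)-3-methoxyphenyl]acetaldehyde | C=CCc1cc(CC=O)c(O[Si](C)(C)C(C)(C)C)c(OC)c1 | intermediate
8 | 2-[5-allyl-2-(tert-butyldimethylsilyloxy)-3-methoxyphenyl]acetic acid | C=CCc1cc(CC(=O)O)c(O[Si](C)(C)C(C)(C)C)c(OC)c1 | intermediate
9 | 2-[5-allyl-2-(tert-butyldimethylsilyloxy)-3-methoxyphenyl]acetyl chloride | C=CCc1cc(CC(=O)Cl)c(O[Si](C)(C)C(C)(C)C)c(OC)c1 | intermediate
10 | vanillin (4-hydroxy-3-methoxybenzaldehyde) | COc1cc(C=O)ccc1O | starting material
11 | 4-formyl-2-methoxyphenyl methanesulfonate | COc1cc(C=O)ccc1OS(C)(=O)=O | intermediate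
12 | [5-allyl-2-(tert-butyldimethylsilyloxy)-3-methoxyphenyl]ketene | C=CCc1cc(C=C=O)c(O[Si](C)(C)C(C)(C)C)c(OC)c1 | intermediate
13 | (3R,4R)-3-[5-allyl-2-(tert-butyldimethylsilyloxy)-3-methoxyphenyl]-4-[3-methoxy-4-(methanesulfonyloxy)phenyl]oxetan-2-one, cis | O=C1O[C@@H](c2ccc(OS(C)(=O)=O)c(OC)c2)[C@H]1c1cc(CC=C)cc(OC)c1O[Si](C)(C)C(C)(C)C | intermediate
14 | caesium 4-allyl-2-methoxy-6-{(3R,4R)-4-[3-methoxy-4-(methanesulfonyloxy)phenyl]-2-oxooxetan-3-yl}phenoxide | O=C1O[C@@H](c2ccc(OS(C)(=O)=O)c(OC)c2)[C@H]1c1cc(CC=C)cc(OC)c1[O-].[Cs+] | intermediate
15 | caesium (2S,3R)-5-allyl-7-methoxy-2-[3-methoxy-4-(methanesulfonyloxy)phenyl]-2,3-dihydrobenzofuran-3-carboxylate, cis | [O-]C(=O)[C@@H]1c2cc(CC=C)cc(OC)c2O[C@@H]1c1ccc(OS(C)(=O)=O)c(OC)c1.[Cs+] | intermediate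
16 | methyl (2S,3R)-5-allyl-7-methoxy-2-[3-methoxy-4-(methanesulfonyloxy)phenyl]-2,3-dihydrobenzofuran-3-carboxylate, cis | COC(=O)[C@@H]1c2cc(CC=C)cc(OC)c2O[C@@H]1c1ccc(OS(C)(=O)=O)c(OC)c1 | intermediate
17 | methyl (2S,3S)-5-allyl-7-methoxy-2-[3-methoxy-4-(methanesulfonyloxy)phenyl]-2,3-dihydrobenzofuran-3-carboxylate, trans | COC(=O)[C@H]1c2cc(CC=C)cc(OC)c2O[C@@H]1c1ccc(OS(C)(=O)=O)c(OC)c1 | intermediate
18 | 4-[(2S,3R)-5-allyl-3-(hydroxymethyl)-7-methoxy-2,3-dihydrobenzofuran-2-yl]-2-methoxyphenyl methanesulfonate, trans | OC[C@H]1c2cc(CC=C)cc(OC)c2O[C@@H]1c1ccc(OS(C)(=O)=O)c(OC)c1 | intermediate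
19 | eugenol (4-allyl-2-methoxyphenol) | C=CCc1ccc(O)c(OC)c1 | starting material
20 | 4-[(2S,3R)-5-allyl-3-[(4-allyl-2-methoxyphenoxy)methyl]-7-methoxy-2,3-dihydrobenzofuran-2-yl]-2-methoxyphenyl methanesulfonate | C=CCc1ccc(OC[C@H]2c3cc(CC=C)cc(OC)c3O[C@@H]2c2ccc(OS(C)(=O)=O)c(OC)c2)c(OC)c1 | intermediate
21 | 4-[(2S,3R)-5-allyl-3-[(4-allyl-2-methoxyphenoxy)methyl]-7-methoxy-2,3-dihydrobenzofuran-2-yl]-2-methoxyphenol, trans | C=CCc1ccc(OC[C@H]2c3cc(CC=C)cc(OC)c3O[C@@H]2c2ccc(O)c(OC)c2)c(OC)c1 | target

## Step count and least certain steps

Total step count: 14. Longest linear sequence: 13 steps (steps 1 to 7 and 9 to 14, from 1); step 8 is a one-step branch from 10.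

Step 10 (ring switch). The most likely failure is attack of the phenoxide at the acyl carbon instead of at lactone C4. Both closures are five-membered, the carbonyl is the harder and more exposed electrophile, and the SN2 path requires the tether to bend into the lactone plane. Acyl attack would transfer the acyl group to the ring A oxygen and open the way to retro-aldol cleavage or dehydration. Fallback, using known reactions, from 13: methanolysis at the acyl carbon (NaOMe cat., MeOH, −20 °C) gives the syn hydroxy ester F1. Buffered desilylation (Bu4NF, AcOH, THF) gives the phenol F2. An intramolecular Mitsunobu etherification (PPh3, DIAD, THF, 0 °C) closes ring B with inversion at the carbinol carbon and returns to the route at 16.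

Step 9 (key step). The most likely failures are three. Dimerisation of the arylketene may outrun its addition to the aldehyde. Facial selectivity may erode because the ortho silyloxy group twists the aryl ring out of the enolate plane. The acid chloride may undergo intramolecular O-acylation with loss of the silyl group before the ketene forms. Fallback from 9: acylation of lithiated (R)-4-benzyloxazolidin-2-one (n-BuLi, THF, −78 °C) gives the imide F3. An Evans syn-aldol reaction (Bu2BOTf, i-Pr2NEt, CH2Cl2, −78 °C, then 11) gives the (2R,3R) adduct F4. LiOH/H2O2 (THF/H2O, 0 °C) removes the auxiliary to give the hydroxy acid F5. Carboxyl activation (PhSO2Cl, pyridine, 0 °C) closes the lactone with retention at both centres and returns to the route at 13.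

Step 2 (para Claisen rearrangement). The most likely failure is deformylation after migration of the allyl group to the formyl-bearing ortho carbon, together with thermal polymerisation at 200 °C. Fallback from 19: the formyl group is put onto the ring that already carries the allyl group. Ortho-formylation (MgCl2, Et3N, paraformaldehyde, MeCN, reflux), with the para position blocked, gives 4 directly.

Step 14 (mesylate cleavage). The most likely failures are elimination of the aryloxide across C3–C9 and migration of an allyl double bond into conjugation under the strongly basic conditions. Fallback from 18, with the mesylate removed before the C9 ether exists: KOH, MeOH/H2O, 60 °C gives the phenol F6. Ac2O in cold aqueous NaOH acetylates the phenoxide selectively to give F7. Mitsunobu coupling with 19 (PPh3, DIAD, THF) gives F8. K2CO3 in MeOH at rt removes the acetate and returns to the route at 21.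

## Further compounds

F1 | step 10 | methyl (2R,3R)-2-[5-allyl-2-(tert-butyldimethylsilyloxy)-3-methoxyphenyl]-3-hydroxy-3-[3-methoxy-4-(methanesulfonyloxy)phenyl]propanoate | COC(=O)[C@H](c1cc(CC=C)cc(OC)c1O[Si](C)(C)C(C)(C)C)[C@@H](O)c1ccc(OS(C)(=O)=O)c(OC)c1
F2 | step 10 | methyl (2R,3R)-2-(5-allyl-2-hydroxy-3-methoxyphenyl)-3-hydroxy-3-[3-methoxy-4-(methanesulfonyloxy)phenyl]propanoate | COC(=O)[C@H](c1cc(CC=C)cc(OC)c1O)[C@@H](O)c1ccc(OS(C)(=O)=O)c(OC)c1
F3 | step 9 | (R)-3-{2-[5-allyl-2-(tert-butyldimethylsilyloxy)-3-methoxyphenyl]acetyl}-4-benzyloxazolidin-2-one | O=C(Cc1cc(CC=C)cc(OC)c1O[Si](C)(C)C(C)(C)C)N1[C@H](Cc2ccccc2)COC1=O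
F4 | step 9 | (R)-3-{(2R,3R)-2-[5-allyl-2-(tert-butyldimethylsilyloxy)-3-methoxyphenyl]-3-hydroxy-3-[3-methoxy-4-(methanesulfonyloxy)phenyl]propanoyl}-4-benzyloxazolidin-2-one | O=C([C@H](c1cc(CC=C)cc(OC)c1O[Si](C)(C)C(C)(C)C)[C@@H](O)c1ccc(OS(C)(=O)=O)c(OC)c1)N1[C@H](Cc2ccccc2)COC1=O
F5 | step 9 | (2R,3R)-2-[5-allyl-2-(tert-butyldimethylsilyloxy)-3-methoxyphenyl]-3-hydroxy-3-[3-methoxy-4-(methanesulfonyloxy)phenyl]propanoic acid | OC(=O)[C@H](c1cc(CC=C)cc(OC)c1O[Si](C)(C)C(C)(C)C)[C@@H](O)c1ccc(OS(C)(=O)=O)c(OC)c1
F0 | step 2 | none | none
F6 | step 14 | 4-[(2S,3R)-5-allyl-3-(hydroxymethyl)-7-methoxy-2,3-dihydrobenzofuran-2-yl]-2-methoxyphenol | OC[C@H]1c2cc(CC=C)cc(OC)c2O[C@@H]1c1ccc(O)c(OC)c1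
F7 | step 14 | 4-[(2S,3R)-5-allyl-3-(hydroxymethyl)-7-methoxy-2,3-dihydrobenzofuran-2-yl]-2-methoxyphenyl acetate | OC[C@H]1c2cc(CC=C)cc(OC)c2O[C@@H]1c1ccc(OC(C)=O)c(OC)c1
F8 | step 14 | 4-[(2S,3R)-5-allyl-3-[(4-allyl-2-methoxyphenoxy)methyl]-7-methoxy-2,3-dihydrobenzofuran-2-yl]-2-methoxyphenyl acetate | C=CCc1ccc(OC[C@H]2c3cc(CC=C)cc(OC)c3O[C@@H]2c2ccc(OC(C)=O)c(OC)c2)c(OC)c1
A1 | alternative 1 | methyl (2S,3R)-5-bromo-7-methoxy-2-[3-methoxy-4-(triisopropylsilyloxy)phenyl]-2,3-dihydrobenzofuran-3-carboxylate, cis | COC(=O)[C@@H]1c2cc(Br)cc(OC)c2O[C@@H]1c1ccc(O[Si](C(C)C)(C(C)C)C(C)C)c(OC)c1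
A2 | alternative 1 | methyl 2-[5-bromo-3-methoxy-2-({3-methoxy-4-[(triisopropylsilyl)oxy]phenyl}methoxy)phenyl]-2-diazoacetate | COC(=O)C(=[N+]=[N-])c1cc(Br)cc(OC)c1OCc1ccc(O[Si](C(C)C)(C(C)C)C(C)C)c(OC)c1
A3 | alternative 2 | (2S,3R)-5-allyl-3-[(4-allyl-2-methoxyphenoxy)methyl]-2-[3-methoxy-4-(methoxymethoxy)phenyl]-2,3-dihydrobenzofuran-7-ol | C=CCc1ccc(OC[C@H]2c3cc(CC=C)cc(O)c3O[C@@H]2c2ccc(OCOC)c(OC)c2)c(OC)c1
A4 | alternative 2 | ethynyl ether of (1S,2R)-2-(4-allylfuran-2-yl)-3-(4-allyl-2-methoxyphenoxy)-1-[3-methoxy-4-(methoxymethoxy)phenyl]propan-1-ol | C#CO[C@@H]([C@@H](COc1ccc(CC=C)cc1OC)c1cc(CC=C)co1)c1ccc(OCOC)c(OC)c1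
A5 | alternative 3 | 1-{[(2S,3R)-5-allyl-7-methoxy-2-[3-methoxy-4-(triisopropylsilyloxy)phenyl]-2,3-dihydrobenzofuran-3-yl]methoxy}-2,2,6,6-tetramethylpiperidine | CC1(C)CCCC(C)(C)N1OC[C@H]1c2cc(CC=C)cc(OC)c2O[C@@H]1c1ccc(O[Si](C(C)C)(C(C)C)C(C)C)c(OC)c1
A6 | alternative 3 | {4-[(1S)-1-(4-allyl-2-bromo-6-methoxyphenoxy)prop-2-en-1-yl]-2-methoxyphenoxy}triisopropylsilane | C=C[C@H](Oc1c(Br)cc(CC=C)cc1OC)c1ccc(O[Si](C(C)C)(C(C)C)C(C)C)c(OC)c1
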